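Step by step the chain swaps one radical for the other and leaves their number unchanged: initiating radical meets starting material and becomes chain carrier, and chain carrier meets partner and gives target and initiating radical again. So the radical count moves through birth from the initiator and through death by scavenger or by pairing.

    partner + chain carrier → target + initiating radical (k1 = 51000 /M/s)
    partner + target ⇌ idle adduct, settled at all times (K2 = 7.5 /M)
    solid reagent ⇌ partner, rate k3*(cs3 - [partner]) while solid is left; crystals form when [partner] > cs3 (cs3 = 0.083 M, k3 = 0.029 /s)
    radical scavenger + initiating radical → ended chains B (k4 = 2.5 × 10⁷ /M/s)
    initiator → 2 initiating radical (k5 = 0.0069 /s)
    starting material + initiating radical → chain carrier (k6 = 25000 /M/s)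
    2 chain carrier → ended chains A (k7 = 1.4 × 10⁶ /M/s)

starting material 0.10 M; solid reagent 0.150 M; initiator 2.0 mM; radical scavenger 0.10 mM; time 30 s

- percent here means starting material units held: one ended chains A counts as two
- what is said of target includes idle adduct
- a doubled species enters its step squared and goes two at a time
- solid reagent is a solid; its amount is given per volume of the solution
- at the start none of the solid reagent is in solution
- the reaction counts as stopped when no species that holds the starting material changes by six tenths of a point or more over the second half of the time
- run time (flask): 30 s

* why nothing more happens at 30 s, or that something still does (for what has run out or reacted, a solid counts together with what of it has only dissolved) (all of the starting material has reacted / it is still moving / the partner has run out first)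
* share of the starting material used up at 30 s
* target at 30 s, in percent of the starting material charged

For whoever takes over this flask: it holds starting material, initiator, scavenger and undissolved solid reagent, with no partner in solution at the start. With the initiator at its charge, radicals are born at 2.76 × 10⁻⁵ M/s, so I give the scavenger's charge about 3.62 s, a delay shorter than the run. After that I let birth balance pairing, which puts the chain carrier near 3.14 × 10⁻⁶ M. Partner then suffers a pseudo-first-order loss of 0.160 /s.

I go round. With no partner in solution the feed is 0.00241 M/s, which would support 0.0150 M of partner; that much partner slows the feed to 0.00197 M/s, which supports 0.0123 M. The rounds close on 0.0127 M, the holding level, the partner concentration at which dissolving feeds just what the chain eats.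

At that level I reckon the chain at 0.00204 M/s. When you come at 30 s, I expect 53.8 % used up, nearly all of it as target, and the flask still moving. I read that figure as high: the reckoning keeps the initiator at its charge, puts the partner at its level at once, and sends none of the partner to the idle adduct. Don't add solid: the holding level contains no amount of it, and I reckon the run draws about 0.0611 M, less than the 0.150 M charged.

The forecast says it is still moving, “still running at roughly half conversion”, with 45 % of target and 46 % used up, a conversion lower than mine.

The flask gives 46.8 % used up and 46.2 % of target, and it is still moving; that conversion lies 7.0 percentage points under my reckoning. The partner in this flask reads 0.0127 M at 30.0 s, beside a holding level of 0.0127 M. For the neighbour flask charged with 0.0050 M of initiator, the same rule gives a lower holding level of 0.00853 M. That neighbour flask reads 0.00875 M of partner at 30.0 s, with 55.4 % used up.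

All constants are invented, and the outcome is calculated.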